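Ring B of the tetralone (C1, C2, C3, C4, C4a, C8a) is cut at C2–C3 and C4–C4a. This leaves the aroyl unit C4a–C8a–C1–C2 and a two-carbon unit C3–C4. In one operation a magnesium-chelated tertiary radical at C2 of an α-bromo-β-keto ester adds to a 1-arylpropyne. The vinyl radical at C4, stabilised by ring C, then closes on C4a, which is ortho to the acyl group and para to the C7 methoxy group of ring A. The benzyl ester at C2 blocks naphthol formation, carries the only stereocentre, directs syn hydrogenation of C3=C4 (3,4-cis) and finally leaves as CO2.

Key step: step 5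

Remark: atoms are numbered as in 1-tetralone (C1 carbonyl, C2 and C3 methyl-bearing, C4 aryl-bearing). Ring A is the dimethoxybenzo ring, ring B the cyclohexanone ring, ring C the pendant aryl ring. tBu-box is 2,2'-(propane-2,2-diyl)bis(4-tert-butyl-4,5-dihydro-1,3-oxazole).

Step 5 uses whichever ligand enantiomer is found to leave open the face of the C2 radical that leads to (S)-8.

Step 1
Reactants: 1 benzyl propanoate; 2 3,4-dimethoxybenzoyl chloride
Product: 3 benzyl 3-(3,4-dimethoxyphenyl)-2-methyl-3-oxopropanoate (racemic)
Conditions: LiN(iPr)2 (2.1 equiv), THF, −78 °C; then 2, −78 °C to 0 °C; aqueous NH4Cl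
Reagents that add atoms: none
Why: Crossed Claisen-type C-acylation, in which the preformed lithium enolate of 1 attacks the acid chloride 2 and the second equivalent of base stores the more acidic β-keto ester as its enolate, so that double acylation is avoided; the C2 centre is racemic here and is erased in step 5.

Step 2
Reactants: 3 benzyl 3-(3,4-dimethoxyphenyl)-2-methyl-3-oxopropanoate
Product: 4 benzyl 2-bromo-3-(3,4-dimethoxyphenyl)-2-methyl-3-oxopropanoate (racemic)
Conditions: NBS, Mg(ClO4)2 (10 mol %), MeCN, rt
Reagents that add atoms: N-bromosuccinimide, O=C1CCC(=O)N1Br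
Why: Lewis-acid-catalysed electrophilic α-bromination of a 1,3-dicarbonyl compound, in which Mg(ClO4)2 speeds enolisation and the enol takes up bromine faster than the acyl-deactivated ring A; the racemic centre becomes a planar radical in step 5.

Step 3
Reactants: 5 5-bromo-2-methoxyphenol
Product: 6 2-(benzyloxy)-4-bromo-1-methoxybenzene
Conditions: BnBr, K2CO3, DMF, rt
Reagents that add atoms: benzyl bromide, BrCc1ccccc1
Why: Williamson ether synthesis, in which the phenoxide of 5 displaces bromide from benzyl bromide; the benzyl ether is chosen because it falls together with the benzyl ester in step 7.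

Step 4
Reactants: 6 2-(benzyloxy)-4-bromo-1-methoxybenzene
Product: 7 2-(benzyloxy)-1-methoxy-4-(prop-1-yn-1-yl)benzene
Conditions: propyne (solution in THF), PdCl2(MeCN)2 (2 mol %), XPhos (6 mol %), Cs2CO3, MeCN, 70 °C, sealed tube
Reagents that add atoms: propyne, CC#C
Why: Copper-free Sonogashira coupling, in which the bulky electron-rich phosphine allows oxidative addition of the electron-rich aryl bromide and the absence of copper avoids oxidative dimerisation of propyne.

Step 5
Reactants: 4 benzyl 2-bromo-3-(3,4-dimethoxyphenyl)-2-methyl-3-oxopropanoate; 7 2-(benzyloxy)-1-methoxy-4-(prop-1-yn-1-yl)benzene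
Product: 8 benzyl (2S)-4-[3-(benzyloxy)-4-methoxyphenyl]-6,7-dimethoxy-2,3-dimethyl-1-oxo-1,2-dihydronaphthalene-2-carboxylate
Conditions: fac-Ir(ppy)3 (1 mol %), Mg(ClO4)2 (30 mol %), tBu-box (33 mol %, the enantiomer that delivers 8), Na2HPO4, 4 Å MS, CH2Cl2, blue LED, −20 °C
Reagents that add atoms: none
Why: Proposed new method: photoexcited fac-Ir(ppy)3 reduces the Mg-chelated bromide 4 to bromide ion and a planar tertiary 1,3-dicarbonyl radical at C2, which adds to the methyl-bearing alkyne carbon of 7 (C2–C3 bond) because only this regiochemistry gives a linear vinyl radical at C4 that is conjugated with the electron-rich ring C. This radical attacks C4a of ring A (C4–C4a bond; ring B closes by 6-endo-trig homolytic aromatic substitution), and the cyclohexadienyl radical is oxidised by the tetravalent iridium form of the photocatalyst and deprotonated by Na2HPO4, so that the step is redox-neutral overall. The closest known reaction types are the visible-light radical [4+2] benzannulation of 2-bromo-1,3-dicarbonyl compounds with alkynes and the enantioselective atom-transfer radical cyclisation of α-bromo-β-keto esters on Mg(ClO4)2/bis(oxazoline) complexes; what is new is their union in an intermolecular addition that builds a quaternary centre. The only new stereocentre, C2, is controlled by the twofold-symmetric ligand, whose tert-butyl groups shield one face of the six-membered chelate formed by Mg and the ketone and ester oxygen atoms, and the bound radical is more electrophilic than the free one, which should hold down the racemic background. Site selectivity on ring A is secured by the substrate: C4a is unhindered and para to the C7 methoxy group, the other ortho carbon C8 is flanked by a methoxy group, and 5-exo attack at C8a is reversible and unproductive. Because C2 bears methyl and ester and no hydrogen, 8 cannot tautomerise to a naphthol and keeps the C3=C4 double bond for step 6.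

Step 6
Reactants: 8 benzyl (2S)-4-[3-(benzyloxy)-4-methoxyphenyl]-6,7-dimethoxy-2,3-dimethyl-1-oxo-1,2-dihydronaphthalene-2-carboxylate
Product: 9 benzyl (2S,3R,4R)-4-[3-(benzyloxy)-4-methoxyphenyl]-6,7-dimethoxy-2,3-dimethyl-1-oxo-1,2,3,4-tetrahydronaphthalene-2-carboxylate
Conditions: [Ir(cod)(PCy3)(py)]PF6 (10 mol %), H2 (50 bar), CH2Cl2, rt
Reagents that add atoms: none
Why: Carbonyl-directed homogeneous hydrogenation of the Crabtree type, in which the cationic iridium centre binds the ester carbonyl oxygen at C2 and delivers both hydrogen atoms to the same face of C3=C4, syn to the ester, which sets 3R and 4R at once and places the C3 methyl group and ring C cis, while benzyl groups and the aryl ketone are left alone by this catalyst.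

Step 7
Reactants: 9 benzyl (2S,3R,4R)-4-[3-(benzyloxy)-4-methoxyphenyl]-6,7-dimethoxy-2,3-dimethyl-1-oxo-1,2,3,4-tetrahydronaphthalene-2-carboxylate
Product: 12 (2S,3R,4R)-4-(3-hydroxy-4-methoxyphenyl)-6,7-dimethoxy-2,3-dimethyl-3,4-dihydronaphthalen-1(2H)-one (target), via keto acid 10 (not isolated), via C2 epimer 11 (not isolated)
Conditions: H2 (1 atm), Pd/C, EtOAc, rt; filter, 50 °C; then DBU (0.2 equiv), toluene, 60 °C
Reagents that add atoms: none
Why: Hydrogenolysis frees the phenol and the β-keto acid 10, which loses CO2 through its enol on gentle warming, and DBU then equilibrates the only epimerisable centre C2 by enolisation towards the more stable 2,3-trans arrangement (both methyl groups equatorial, ring C pseudoaxial), while C3 and C4 are not acidic enough to be touched.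

Compound list
1 | benzyl propanoate | CCC(=O)OCc1ccccc1 | starting material
2 | 3,4-dimethoxybenzoyl chloride | COc1ccc(C(=O)Cl)cc1OC | starting material
3 | benzyl 3-(3,4-dimethoxyphenyl)-2-methyl-3-oxopropanoate (racemic) | COc1ccc(C(=O)C(C)C(=O)OCc2ccccc2)cc1OC | intermediate
4 | benzyl 2-bromo-3-(3,4-dimethoxyphenyl)-2-methyl-3-oxopropanoate (racemic) | COc1ccc(C(=O)C(C)(Br)C(=O)OCc2ccccc2)cc1OC | intermediate
5 | 5-bromo-2-methoxyphenol | COc1ccc(Br)cc1O | starting material
6 | 2-(benzyloxy)-4-bromo-1-methoxybenzene | COc1ccc(Br)cc1OCc1ccccc1 | intermediate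
7 | 2-(benzyloxy)-1-methoxy-4-(prop-1-yn-1-yl)benzene | CC#Cc1ccc(OC)c(OCc2ccccc2)c1 | intermediate
8 | benzyl (2S)-4-[3-(benzyloxy)-4-methoxyphenyl]-6,7-dimethoxy-2,3-dimethyl-1-oxo-1,2-dihydronaphthalene-2-carboxylate | COc1cc2c(cc1OC)C(=O)[C@@](C)(C(=O)OCc1ccccc1)C(C)=C2c1ccc(OC)c(OCc2ccccc2)c1 | intermediate
9 | benzyl (2S,3R,4R)-4-[3-(benzyloxy)-4-methoxyphenyl]-6,7-dimethoxy-2,3-dimethyl-1-oxo-1,2,3,4-tetrahydronaphthalene-2-carboxylate | COc1cc2c(cc1OC)C(=O)[C@@](C)(C(=O)OCc1ccccc1)[C@H](C)[C@@H]2c1ccc(OC)c(OCc2ccccc2)c1 | intermediate
10 | (2S,3R,4R)-4-(3-hydroxy-4-methoxyphenyl)-6,7-dimethoxy-2,3-dimethyl-1-oxo-1,2,3,4-tetrahydronaphthalene-2-carboxylic acid | COc1cc2c(cc1OC)C(=O)[C@@](C)(C(=O)O)[C@H](C)[C@@H]2c1ccc(OC)c(O)c1 | intermediate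
11 | (2R,3R,4R)-4-(3-hydroxy-4-methoxyphenyl)-6,7-dimethoxy-2,3-dimethyl-3,4-dihydronaphthalen-1(2H)-one (C2 epimer of the target) | COc1ccc([C@@H]2c3cc(OC)c(OC)cc3C(=O)[C@H](C)[C@@H]2C)cc1O | intermediate
12 | (2S,3R,4R)-4-(3-hydroxy-4-methoxyphenyl)-6,7-dimethoxy-2,3-dimethyl-3,4-dihydronaphthalen-1(2H)-one | COc1ccc([C@@H]2c3cc(OC)c(OC)cc3C(=O)[C@@H](C)[C@@H]2C)cc1O | target

Total step count: 7. Longest linear sequence: 5 steps (1, 2, 5, 6, 7 or 3, 4, 5, 6, 7).

The three steps most likely to fail are steps 5, 6 and 7.

Step 5 may suffer from three processes: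
- insufficient facial discrimination at the chelated C2 radical, because unbound radical reacts as a racemic background;
- bromine-atom transfer to the vinyl radical outrunning ring closure;
- slow addition of a tertiary radical to an internal alkyne.

The fallback gives up asymmetric induction and uses known chemistry. It sets out from 3 and 7. The C2 radical is generated with Mn(OAc)3·2H2O (2.2 equiv) in AcOH at 70 °C. This is the established oxidative radical annulation by trivalent manganese, in which a second equivalent of oxidant rearomatises ring A. The product is racemic benzyl 4-[3-(benzyloxy)-4-methoxyphenyl]-6,7-dimethoxy-2,3-dimethyl-1-oxo-1,2-dihydronaphthalene-2-carboxylate F1. Its enantiomers are separated by preparative chromatography on a chiral stationary phase, and the (S)-enantiomer is compound 8, where the route is rejoined.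

Step 6 may suffer from sluggish or undirected hydrogen delivery to the hindered tetrasubstituted double bond, that is, poor facial selectivity if the ester binds the iridium centre only weakly.

Step 7 may suffer from over-reduction of the electron-rich aryl ketone during hydrogenolysis. The fallback removes both benzyl groups without any reductant. It sets out from 9. BCl3 and pentamethylbenzene in CH2Cl2 at −78 °C cleave the aryl benzyl ether and the benzyl ester. No methoxy group stands ortho to the carbonyl, so the methyl ethers should hold. Aqueous work-up gives the same keto acid 10, which is decarboxylated at 50 °C and equilibrated with DBU as before, so the route is rejoined at 12. This fallback makes no new compound (F0).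

Further compounds
F1 | step 5 | racemic benzyl 4-[3-(benzyloxy)-4-methoxyphenyl]-6,7-dimethoxy-2,3-dimethyl-1-oxo-1,2-dihydronaphthalene-2-carboxylate | COc1cc2c(cc1OC)C(=O)C(C)(C(=O)OCc1ccccc1)C(C)=C2c1ccc(OC)c(OCc2ccccc2)c1
F0 | step 7 | none | none
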